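**Retrosynthetic overview**

1. Feature: ring A (C4a, C5, C6, C7, C8, C8a) carries oxygen on the alternate carbons C5, C7 and C8a, with the extra methoxy on C8 between C7 and C8a. C5 and C7 are therefore read as an ester and a ketone carbonyl, while C2, C4 and C8a stay locked in ring C as a 4-pyranone.
2. Backwards: remove the O5 and O7 methyl groups, then cut C5–C6 (Claisen) to open ring A. This gives a 4-pyranone with a methyl ester (C5) on C4a and a 1-methoxy-2-oxopropyl chain (C8–C7–C6) on C8a.
3. C7–C8 comes from lateral acetylation of the 2-methoxymethyl pyranone. Ring C comes from C4–C4a C-acylation of methyl 4-methoxyacetoacetate with the ring B arylpropioloyl chloride, followed by O1–C2 oxa-Michael closure.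
4. The ring B alkynoic acid comes from 2,3,4-trimethoxybenzaldehyde by Dakin oxidation, O-methylation, iodination and Sonogashira coupling with propiolic acid.
5. Ring order: ring B (bought), ring C (step 6), ring A (step 8).

Key step: step 8

Assumption: flavone numbering (O1, C2, C3, C4, C4a, C5 to C8, C8a) is used for the corresponding atoms of all precursors. The only stereocenter on the route (C8 of 12) is racemic, epimerisable and erased on aromatisation, so the achiral target needs no stereocontrol.

**Route**

Step 1
Reactants: 1 2,3,4-trimethoxybenzaldehyde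
Product: 3 2,3,4-trimethoxyphenol, via 2,3,4-trimethoxyphenyl formate 2 (not isolated)
Conditions: mCPBA, CH2Cl2, 0 °C to rt; aq. NaHCO3 wash; then K2CO3 (cat.), MeOH, rt
Reagents that add atoms: mCPBA (OOC(=O)c1cccc(Cl)c1)
Why: Baeyer–Villiger (Dakin-type) oxidation, in which the electron-rich aryl group with ortho and para methoxy groups migrates in preference to hydrogen, and methanolysis of the aryl formate frees the phenol.

Step 2
Reactants: 3 2,3,4-trimethoxyphenol
Product: 4 1,2,3,4-tetramethoxybenzene
Conditions: Me2SO4, K2CO3, acetone, reflux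
Reagents that add atoms: dimethyl sulfate (COS(=O)(=O)OC)
Why: Williamson O-methylation of a phenoxide, with no competing nucleophilic site.

Step 3
Reactants: 4 1,2,3,4-tetramethoxybenzene
Product: 5 1-iodo-2,3,4,5-tetramethoxybenzene
Conditions: NIS (1.0 equiv), TFA (cat.), MeCN, rt, dark
Reagents that add atoms: N-iodosuccinimide (O=C1CCC(=O)N1I)
Why: Electrophilic aromatic iodination; the two free positions are equivalent by symmetry, so only one mono-iodide can form, and one equivalent of NIS limits di-iodination.

Step 4
Reactants: 5 1-iodo-2,3,4,5-tetramethoxybenzene; 6 propiolic acid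
Product: 7 3-(2,3,4,5-tetramethoxyphenyl)prop-2-ynoic acid
Conditions: Pd(PPh3)4 (cat.), DBU, DMSO, 35 °C; then aq. HCl
Reagents that add atoms: none
Why: Copper-free Sonogashira coupling of the aryl iodide with propiolic acid as its DBU carboxylate, run at mild temperature so that the arylpropiolic acid should not decarboxylate.

Step 5
Reactants: 7 3-(2,3,4,5-tetramethoxyphenyl)prop-2-ynoic acid
Product: 8 3-(2,3,4,5-tetramethoxyphenyl)prop-2-ynoyl chloride
Conditions: (COCl)2, DMF (cat.), CH2Cl2, 0 °C to rt; evaporate, use crude
Reagents that add atoms: oxalyl chloride (ClC(=O)C(=O)Cl)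
Why: Acid chloride formation through the Vilsmeier-type chloroiminium, at low temperature so that HCl should not add across the alkyne.

Step 6
Reactants: 8 3-(2,3,4,5-tetramethoxyphenyl)prop-2-ynoyl chloride; 9 methyl 4-methoxy-3-oxobutanoate (methyl 4-methoxyacetoacetate)
Product: 11 methyl 2-(methoxymethyl)-4-oxo-6-(2,3,4,5-tetramethoxyphenyl)-4H-pyran-3-carboxylate, via acyclic tricarbonyl ester 10 (not isolated)
Conditions: 9, MgCl2, pyridine, CH2Cl2, 0 °C; then 8, 0 °C to rt; 1 M HCl wash; crude, Et3N (cat.), CH2Cl2, rt
Reagents that add atoms: none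
Why: Soft-enolisation C-acylation of the chelated magnesium enolate (Rathke conditions) forms C4–C4a, and the enol oxygen of the methoxyacetyl ketone then adds 6-endo-dig to the ynone β-carbon (oxa-Michael, the classical γ-pyrone synthesis from β-keto esters and arylpropioloyl chlorides) to close ring C.

Step 7
Reactants: 11 methyl 2-(methoxymethyl)-4-oxo-6-(2,3,4,5-tetramethoxyphenyl)-4H-pyran-3-carboxylate
Product: 12 methyl 2-(1-methoxy-2-oxopropyl)-4-oxo-6-(2,3,4,5-tetramethoxyphenyl)-4H-pyran-3-carboxylate (racemic)
Conditions: LiN(SiMe3)2 (1.2 equiv), THF, −78 °C; then MeC(O)N(OMe)Me, −78 to 0 °C; aq. NH4Cl at −78 °C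
Reagents that add atoms: N-methoxy-N-methylacetamide (CC(=O)N(C)OC)
Why: Lateral (vinylogous) deprotonation of the CH2OMe group, which is γ to both the C4 ketone and the ester through the ring double bond, gives a dienolate that is C-acylated at the exocyclic carbon by the Weinreb amide (crossed Claisen-type acylation); the chelated tetrahedral adduct masks the ketone until work-up, which prevents double acylation and premature ring closure, and the new C8 stereocenter forms as the racemate.

Step 8
Reactants: 12 methyl 2-(1-methoxy-2-oxopropyl)-4-oxo-6-(2,3,4,5-tetramethoxyphenyl)-4H-pyran-3-carboxylate (racemic)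
Product: 13 5,7-dihydroxy-8-methoxy-2-(2,3,4,5-tetramethoxyphenyl)-4H-chromen-4-one
Conditions: LiN(SiMe3)2 (3.5 equiv), THF, −78 °C to rt; then 1 M HCl
Reagents that add atoms: none
Why: The first equivalent of base removes the C8 proton, which lies between the C7 ketone and the vinylogous C4/C5 carbonyl system, and further base sets up, in equilibrium, the methyl-side (C6) enolate; this adds to the ester carbon C5, methoxide leaves, and enolisation gives the aromatic 5,7-diol, whose phenoxide formation makes the sequence irreversible. The closest known reaction type is the base-induced intramolecular Claisen (Dieckmann-type) cyclisation of 2-(2-oxopropyl)aroates to 1,3-dihydroxyarenes, as used in biomimetic polyketide foldings. Ring A closes in a 6-exo-trig mode, the ester C=O being exocyclic to the forming ring. No stereocenter is created, and the racemic C8 centre of 12 is erased on aromatisation. The step needs attack of C6, not C8, on C5 and an intact pyranone: C8 could close only a four-membered ring, attack of C6 on C4 would give a bridged anti-Bredt alkene, and the hindered, non-nucleophilic amide base should not add to C2 or C8a of ring C.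

Step 9
Reactants: 13 5,7-dihydroxy-8-methoxy-2-(2,3,4,5-tetramethoxyphenyl)-4H-chromen-4-one
Product: 14 5,7,8-trimethoxy-2-(2,3,4,5-tetramethoxyphenyl)-4H-chromen-4-one (target, CNP0482056.0)
Conditions: Me2SO4 (excess), K2CO3, acetone, reflux
Reagents that add atoms: dimethyl sulfate (COS(=O)(=O)OC)
Why: Double Williamson O-methylation; excess reagent and prolonged reflux should also methylate the 5-OH, which is hydrogen-bonded to the C4 carbonyl.

**Compound list**

1 | 2,3,4-trimethoxybenzaldehyde | COc1ccc(C=O)c(OC)c1OC | starting material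
2 | 2,3,4-trimethoxyphenyl formate | COc1ccc(OC=O)c(OC)c1OC | intermediate
3 | 2,3,4-trimethoxyphenol | COc1ccc(O)c(OC)c1OC | intermediate
4 | 1,2,3,4-tetramethoxybenzene | COc1ccc(OC)c(OC)c1OC | intermediate
5 | 1-iodo-2,3,4,5-tetramethoxybenzene | COc1cc(I)c(OC)c(OC)c1OC | intermediate
6 | propiolic acid (prop-2-ynoic acid) | C#CC(=O)O | starting material
7 | 3-(2,3,4,5-tetramethoxyphenyl)prop-2-ynoic acid | COc1cc(C#CC(=O)O)c(OC)c(OC)c1OC | intermediate
8 | 3-(2,3,4,5-tetramethoxyphenyl)prop-2-ynoyl chloride | COc1cc(C#CC(=O)Cl)c(OC)c(OC)c1OC | intermediate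
9 | methyl 4-methoxy-3-oxobutanoate (methyl 4-methoxyacetoacetate) | COCC(=O)CC(=O)OC | starting material
10 | methyl 2-(2-methoxyacetyl)-3-oxo-5-(2,3,4,5-tetramethoxyphenyl)pent-4-ynoate (racemic, largely enolised) | COCC(=O)C(C(=O)OC)C(=O)C#Cc1cc(OC)c(OC)c(OC)c1OC | intermediate
11 | methyl 2-(methoxymethyl)-4-oxo-6-(2,3,4,5-tetramethoxyphenyl)-4H-pyran-3-carboxylate | COCc1oc(-c2cc(OC)c(OC)c(OC)c2OC)cc(=O)c1C(=O)OC | intermediate
12 | methyl 2-(1-methoxy-2-oxopropyl)-4-oxo-6-(2,3,4,5-tetramethoxyphenyl)-4H-pyran-3-carboxylate (racemic, configurationally labile) | COC(C(C)=O)c1oc(-c2cc(OC)c(OC)c(OC)c2OC)cc(=O)c1C(=O)OC | intermediate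
13 | 5,7-dihydroxy-8-methoxy-2-(2,3,4,5-tetramethoxyphenyl)-4H-chromen-4-one | COc1c(O)cc(O)c2c(=O)cc(-c3cc(OC)c(OC)c(OC)c3OC)oc12 | intermediate
14 | 5,7,8-trimethoxy-2-(2,3,4,5-tetramethoxyphenyl)-4H-chromen-4-one | COc1cc(-c2cc(=O)c3c(OC)cc(OC)c(OC)c3o2)c(OC)c(OC)c1OC | target

**Step count**

Total step count: 9. Longest linear sequence: 9 steps (1 to 14); compounds 6 and 9 enter as bought partners.

**Steps most likely to fail**

Step 8 (key Claisen closure). The resting C8 anion may not give enough of the C6 enolate. The C5 ester is a deactivated, vinylogous carbonate-type electrophile. Liberated methoxide may instead cause retro-Claisen loss of the acetyl group or conjugate opening of ring C. The fallback builds ring C last by the classical chalcone route. It sets out from compound 4: Rieche formylation (Cl2CHOMe, TiCl4, CH2Cl2, 0 °C) should give 2,3,4,5-tetramethoxybenzaldehyde F1, the only possible regioisomer. Claisen–Schmidt condensation of this with purchased 2'-hydroxy-3',4',6'-trimethoxyacetophenone (CC(=O)c1c(O)c(OC)c(OC)cc1OC; KOH, EtOH, rt) should give (E)-1-(2-hydroxy-3,4,6-trimethoxyphenyl)-3-(2,3,4,5-tetramethoxyphenyl)prop-2-en-1-one F2. Oxidative cyclisation with I2 (cat.) in DMSO at 130 °C should then give the flavone directly, rejoining the route at the target 14.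

Step 7 (lateral acetylation). The doubly stabilised dienolate may add too slowly to the Weinreb amide, may be acylated on oxygen, or the alkoxide of the tetrahedral adduct may engage the neighbouring ester. The fallback replaces acylation by aldol addition and oxidation. It sets out from compound 11: the same lithium dienolate (LiN(SiMe3)2, THF, −78 °C) is treated with acetaldehyde and quenched with AcOH at −78 °C, to prevent lactonisation of the aldolate onto the C3 ester. This should give methyl 2-(2-hydroxy-1-methoxypropyl)-4-oxo-6-(2,3,4,5-tetramethoxyphenyl)-4H-pyran-3-carboxylate F3 as a mixture of racemic diastereomers. Dess–Martin periodinane (NaHCO3, CH2Cl2, rt) should oxidise the secondary alcohol and return the route at compound 12.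

Step 6 (acylation and pyranone closure). O-acylation of the enolate, conjugate addition of pyridine to the ynoyl chloride, or incomplete 6-endo closure may erode the step. The fallback changes the nucleophile to an enamine. It sets out from compound 9: condensation with pyrrolidine (toluene, Dean–Stark) should give methyl (2E)-4-methoxy-3-(pyrrolidin-1-yl)but-2-enoate F4. C-acylation of its nucleophilic α-carbon with acid chloride 8 (Et3N, CH2Cl2, 0 °C) should give methyl 2-[2-methoxy-1-(pyrrolidin-1-yl)ethylidene]-3-oxo-5-(2,3,4,5-tetramethoxyphenyl)pent-4-ynoate F5. Aqueous HCl in THF should hydrolyse the enaminone to tricarbonyl 10, which cyclises as before, rejoining the route at compound 11.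

**Further compounds**

F1 | step 8 | 2,3,4,5-tetramethoxybenzaldehyde | COc1cc(C=O)c(OC)c(OC)c1OC
F2 | step 8 | (E)-1-(2-hydroxy-3,4,6-trimethoxyphenyl)-3-(2,3,4,5-tetramethoxyphenyl)prop-2-en-1-one | COc1cc(/C=C/C(=O)c2c(O)c(OC)c(OC)cc2OC)c(OC)c(OC)c1OC
F3 | step 7 | methyl 2-(2-hydroxy-1-methoxypropyl)-4-oxo-6-(2,3,4,5-tetramethoxyphenyl)-4H-pyran-3-carboxylate (mixture of racemic diastereomers) | COC(C(C)O)c1oc(-c2cc(OC)c(OC)c(OC)c2OC)cc(=O)c1C(=O)OC
F4 | step 6 | methyl (2E)-4-methoxy-3-(pyrrolidin-1-yl)but-2-enoate | COC/C(=C\C(=O)OC)N1CCCC1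
F5 | step 6 | methyl 2-[2-methoxy-1-(pyrrolidin-1-yl)ethylidene]-3-oxo-5-(2,3,4,5-tetramethoxyphenyl)pent-4-ynoate (alkene geometry not defined) | COCC(N1CCCC1)=C(C(=O)OC)C(=O)C#Cc1cc(OC)c(OC)c(OC)c1OC
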